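**Assumption:** reagents that stand only over the arrow are named (with SMILES where they add atoms) and carry no number; numbers go to the starting materials that supply the skeleton, to in-flask intermediates and to products. The target is (13S)-13-hydroxy-1-(2,4,6-trihydroxyphenyl)hexadecan-1-one.

## Retrosynthetic overview

1. Target ⇒ its tris-O-benzyl 2,3-didehydro (enone) precursor; one final H2/Pd/C step saturates C2=C3 and frees the three phenols, after the C13 silyl ether has been removed.
2. Enone ⇒ β-hydroxy ketone ⇒ key C2–C3 disconnection: intermolecular aldol of the lithium enolate of 2,4,6-tris(benzyloxy)acetophenone with (S)-11-silyloxytetradecanal.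
3. That aldehyde ⇒ methyl (R)-11-hydroxytetradec-13-enoate ⇒ Brown asymmetric allylation of methyl 11-oxoundecanoate, which sets the only stereocentre; the allyl group becomes the propyl terminus on hydrogenation.
4. Methyl 11-oxoundecanoate ⇒ methyl undec-10-enoate (hydroboration, oxidation); the aryl ketone ⇒ 2,4,6-trihydroxyacetophenone and benzyl bromide.
5. No ring is formed: the only ring, the phloroglucinol nucleus, is bought intact.

## Route

Step 1
Reactants: 1 methyl undec-10-enoate
Product: 3 methyl 11-hydroxyundecanoate, via alkylborane 2 (not isolated)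
Conditions: 9-BBN (1.1 equiv, 0.5 M in THF), 0 °C → rt; then 3 M aq NaOAc, 30% H2O2, 0 → 40 °C
Reagents that add atoms: hydrogen peroxide, OO
Why: Anti-Markovnikov hydroboration–oxidation, in which bulky 9-BBN puts boron only on the terminal carbon and ignores the ester, and the buffered peroxide oxidation avoids saponification.

Step 2
Reactants: 3 methyl 11-hydroxyundecanoate
Product: 4 methyl 11-oxoundecanoate
Conditions: TEMPO (0.1 equiv), PhI(OAc)2 (1.1 equiv), CH2Cl2, rt
Reagents that add atoms: none
Why: TEMPO/oxoammonium oxidation of a primary alcohol stops cleanly at the aldehyde in dry CH2Cl2 and leaves the ester alone.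

Step 3
Reactants: 4 methyl 11-oxoundecanoate; 5 allylmagnesium bromide
Product: 8 methyl (11R)-11-hydroxytetradec-13-enoate, via allylborane 6 (not isolated), via borinate ester 7 (not isolated)
Conditions: (–)-Ipc2BOMe [from (+)-α-pinene] (1.3 equiv), 5 (1.2 equiv, 1.0 M in Et2O), Et2O, –78 °C → rt, 1 h; then 4 (1.0 equiv), –78 °C, 3 h; then NaH2PO4/Na2HPO4 buffer (pH 7), MeOH, 30% H2O2, 0 °C → rt
Reagents that add atoms: none
Why: Brown asymmetric carbonyl allylation, in which the (+)-α-pinene-derived allylborane adds through a chair six-membered transition state to the Si face of the aldehyde and so sets the 11R centre (the future 13S carbinol), while at –78 °C the Grignard-free borane does not touch the methyl ester.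

Step 4
Reactants: 8 methyl (11R)-11-hydroxytetradec-13-enoate
Product: 9 methyl (11R)-11-[(tert-butyldimethylsilyl)oxy]tetradec-13-enoate
Conditions: TBSCl (1.3 equiv), imidazole (2.5 equiv), DMF, rt
Reagents that add atoms: tert-butyldimethylsilyl chloride, CC(C)(C)[Si](C)(C)Cl
Why: Standard imidazole-promoted silylation of a secondary alcohol, which occurs at oxygen and leaves the configuration of the carbinol carbon unchanged.

Step 5
Reactants: 9 methyl (11R)-11-[(tert-butyldimethylsilyl)oxy]tetradec-13-enoate
Product: 10 methyl (11S)-11-[(tert-butyldimethylsilyl)oxy]tetradecanoate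
Conditions: H2 (1 atm), PtO2 (2 mol%), EtOAc, rt
Reagents that add atoms: none
Why: Catalytic hydrogenation of the terminal alkene turns allyl into propyl without touching any bond at the stereocentre, so the descriptor changes from R to S only because propyl now ranks below the long chain.

Step 6
Reactants: 10 methyl (11S)-11-[(tert-butyldimethylsilyl)oxy]tetradecanoate
Product: 11 (11S)-11-[(tert-butyldimethylsilyl)oxy]tetradecan-1-ol
Conditions: LiAlH4 (0.75 equiv), THF, 0 °C; then H2O, 15% aq NaOH, H2O
Reagents that add atoms: none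
Why: Hydride reduction of the methyl ester to the primary alcohol, which a secondary TBS ether survives at 0 °C.

Step 7
Reactants: 11 (11S)-11-[(tert-butyldimethylsilyl)oxy]tetradecan-1-ol
Product: 12 (11S)-11-[(tert-butyldimethylsilyl)oxy]tetradecanal
Conditions: TEMPO (0.1 equiv), PhI(OAc)2 (1.1 equiv), CH2Cl2, rt
Reagents that add atoms: none
Why: TEMPO/oxoammonium oxidation gives the aldehyde without over-oxidation or loss of the silyl ether; the aldehyde is used at once.

Step 8
Reactants: 13 2,4,6-trihydroxyacetophenone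
Product: 14 1-[2,4,6-tris(benzyloxy)phenyl]ethan-1-one
Conditions: BnBr (3.6 equiv), K2CO3 (5 equiv), DMF, 80 °C; recrystallise
Reagents that add atoms: benzyl bromide, BrCc1ccccc1
Why: Williamson etherification, in which excess benzyl bromide and K2CO3 in hot DMF also alkylate the two hydrogen-bonded ortho phenols, and minor C-benzylated material is removed by crystallisation.

Step 9
Reactants: 14 1-[2,4,6-tris(benzyloxy)phenyl]ethan-1-one; 12 (11S)-11-[(tert-butyldimethylsilyl)oxy]tetradecanal
Product: 16 (13S)-13-[(tert-butyldimethylsilyl)oxy]-3-hydroxy-1-[2,4,6-tris(benzyloxy)phenyl]hexadecan-1-one (C3 epimer mixture), via lithium enolate 15 (not isolated)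
Conditions: 14 (1.2 equiv), LiN(iPr)2 (1.2 equiv, commercial solution), THF, –78 °C, 45 min; then 12 (1.0 equiv), –78 °C, 1 h; AcOH, –78 °C
Reagents that add atoms: none
Why: Directed intermolecular aldol addition, in which the ketone can enolise only at its methyl group so one preformed lithium enolate adds to the aldehyde at –78 °C faster than it deprotonates it; the new C3 carbinol forms as an epimer mixture that step 10 erases, and C13 is untouched.

Step 10
Reactants: 16 (13S)-13-[(tert-butyldimethylsilyl)oxy]-3-hydroxy-1-[2,4,6-tris(benzyloxy)phenyl]hexadecan-1-one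
Product: 18 (2E,13S)-13-[(tert-butyldimethylsilyl)oxy]-1-[2,4,6-tris(benzyloxy)phenyl]hexadec-2-en-1-one, via mesylate 17 (not isolated)
Conditions: MsCl (1.5 equiv), Et3N (3 equiv), CH2Cl2, 0 °C; then DBU (2 equiv), 0 °C → rt
Reagents that add atoms: none
Why: Mesylation followed by E1cB elimination of the β-mesyloxy ketone gives the conjugated E-enone and removes the C3 stereocentre.

Step 11
Reactants: 18 (2E,13S)-13-[(tert-butyldimethylsilyl)oxy]-1-[2,4,6-tris(benzyloxy)phenyl]hexadec-2-en-1-one
Product: 19 (2E,13S)-13-hydroxy-1-[2,4,6-tris(benzyloxy)phenyl]hexadec-2-en-1-one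
Conditions: HF·pyridine, THF/pyridine, 0 °C → rt (plastic vessel)
Reagents that add atoms: none
Why: Fluoride-driven desilylation breaks only the Si–O bond, so C13 keeps its configuration, and benzyl ethers and the enone are inert to these mildly acidic conditions.

Step 12
Reactants: 19 (2E,13S)-13-hydroxy-1-[2,4,6-tris(benzyloxy)phenyl]hexadec-2-en-1-one
Product: 20 (13S)-13-hydroxy-1-(2,4,6-trihydroxyphenyl)hexadecan-1-one
Conditions: H2 (1 atm), 10% Pd/C, EtOAc/EtOH 1:1, rt; stop when the benzylated species are consumed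
Reagents that add atoms: none
Why: Catalytic hydrogenation with hydrogenolysis saturates the enone C=C and cleaves the three aryl benzyl ethers, while the hydrogen-bonded 2,4,6-trihydroxyaryl ketone, a vinylogous acid, resists reduction and the remote C13 carbinol is unaffected.

## Compound list

1 | methyl undec-10-enoate | C=CCCCCCCCCC(=O)OC | starting material
2 | methyl 11-(9-borabicyclo[3.3.1]nonan-9-yl)undecanoate | COC(=O)CCCCCCCCCCB1C2CCCC1CCC2 | intermediate
3 | methyl 11-hydroxyundecanoate | COC(=O)CCCCCCCCCCO | intermediate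
4 | methyl 11-oxoundecanoate | COC(=O)CCCCCCCCCC=O | intermediate
5 | allylmagnesium bromide | C=CC[Mg]Br | starting material
6 | (–)-B-allyldiisopinocampheylborane, from (+)-α-pinene | C=CCB([C@H]1[C@H](C)[C@H]2C[C@@H](C1)C2(C)C)[C@H]1[C@H](C)[C@H]2C[C@@H](C1)C2(C)C | intermediate
7 | methyl (11R)-11-[(diisopinocampheylboranyl)oxy]tetradec-13-enoate | COC(=O)CCCCCCCCC[C@@H](OB([C@H]1[C@H](C)[C@H]2C[C@@H](C1)C2(C)C)[C@H]1[C@H](C)[C@H]2C[C@@H](C1)C2(C)C)CC=C | intermediate
8 | methyl (11R)-11-hydroxytetradec-13-enoate | COC(=O)CCCCCCCCC[C@@H](O)CC=C | intermediate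
9 | methyl (11R)-11-[(tert-butyldimethylsilyl)oxy]tetradec-13-enoate | COC(=O)CCCCCCCCC[C@@H](O[Si](C)(C)C(C)(C)C)CC=C | intermediate
10 | methyl (11S)-11-[(tert-butyldimethylsilyl)oxy]tetradecanoate | COC(=O)CCCCCCCCC[C@@H](O[Si](C)(C)C(C)(C)C)CCC | intermediate
11 | (11S)-11-[(tert-butyldimethylsilyl)oxy]tetradecan-1-ol | OCCCCCCCCCC[C@@H](O[Si](C)(C)C(C)(C)C)CCC | intermediate
12 | (11S)-11-[(tert-butyldimethylsilyl)oxy]tetradecanal | O=CCCCCCCCCC[C@@H](O[Si](C)(C)C(C)(C)C)CCC | intermediate
13 | 2,4,6-trihydroxyacetophenone | CC(=O)c1c(O)cc(O)cc1O | starting material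
14 | 1-[2,4,6-tris(benzyloxy)phenyl]ethan-1-one | CC(=O)c1c(OCc2ccccc2)cc(OCc2ccccc2)cc1OCc1ccccc1 | intermediate
15 | lithium 1-[2,4,6-tris(benzyloxy)phenyl]ethen-1-olate | [Li]OC(=C)c1c(OCc2ccccc2)cc(OCc2ccccc2)cc1OCc1ccccc1 | intermediate
16 | (13S)-13-[(tert-butyldimethylsilyl)oxy]-3-hydroxy-1-[2,4,6-tris(benzyloxy)phenyl]hexadecan-1-one, C3 epimer mixture | CCC[C@H](O[Si](C)(C)C(C)(C)C)CCCCCCCCCC(O)CC(=O)c1c(OCc2ccccc2)cc(OCc2ccccc2)cc1OCc1ccccc1 | intermediate
17 | (13S)-13-[(tert-butyldimethylsilyl)oxy]-1-oxo-1-[2,4,6-tris(benzyloxy)phenyl]hexadecan-3-yl methanesulfonate, C3 epimer mixture | CCC[C@H](O[Si](C)(C)C(C)(C)C)CCCCCCCCCC(OS(C)(=O)=O)CC(=O)c1c(OCc2ccccc2)cc(OCc2ccccc2)cc1OCc1ccccc1 | intermediate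
18 | (2E,13S)-13-[(tert-butyldimethylsilyl)oxy]-1-[2,4,6-tris(benzyloxy)phenyl]hexadec-2-en-1-one | CCC[C@H](O[Si](C)(C)C(C)(C)C)CCCCCCCCC/C=C/C(=O)c1c(OCc2ccccc2)cc(OCc2ccccc2)cc1OCc1ccccc1 | intermediate
19 | (2E,13S)-13-hydroxy-1-[2,4,6-tris(benzyloxy)phenyl]hexadec-2-en-1-one | CCC[C@H](O)CCCCCCCCC/C=C/C(=O)c1c(OCc2ccccc2)cc(OCc2ccccc2)cc1OCc1ccccc1 | intermediate
20 | (13S)-13-hydroxy-1-(2,4,6-trihydroxyphenyl)hexadecan-1-one | CCC[C@H](O)CCCCCCCCCCCC(=O)c1c(O)cc(O)cc1O | target

## Summary

Total step count: 12. Longest linear sequence: 11 steps (steps 1–7, then 9–12); step 8 makes the second fragment.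

Three steps most likely to fail:

Step 3. The risks are an enantiomeric excess below about 90% and attack on the methyl ester if any allylmagnesium bromide survives. The fallback sets out from aldehyde 4 and sets the carbinol by catalytic asymmetric alkyl transfer instead of allylation. n-Pr2Zn (2 equiv), Ti(OiPr)4 (1.2 equiv) and (1R,2R)-N,N′-bis(trifluoromethanesulfonyl)cyclohexane-1,2-diamine (5 mol%) in toluene at –20 °C deliver propyl to the Si face, the same facial sense that gives (S)-1-phenylpropan-1-ol from benzaldehyde and Et2Zn. Dialkylzincs tolerate the ester, and the product is methyl (11S)-11-hydroxytetradecanoate F1 with no alkene left to hydrogenate. Silylation of F1 with TBSCl and imidazole in DMF comes back to the route at 10.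

Step 9. The risk is that the hindered lithium enolate deprotonates the enolisable aldehyde, leading to self-aldol of 12, recovered 14 or retro-aldol on warming. The fallback sets out from ketone 14, which TMSOTf and Et3N (CH2Cl2, 0 °C) convert into the isolable silyl enol ether trimethyl({1-[2,4,6-tris(benzyloxy)phenyl]ethenyl}oxy)silane F2. A Mukaiyama aldol of F2 with aldehyde 12 under BF3·OEt2 (CH2Cl2, –78 °C) has no basic species present, so the aldehyde cannot be enolised. Aqueous work-up removes the trimethylsilyl group and comes back to the route at aldol 16.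

Step 12. The risks are over-reduction of the aryl ketone before the phenols are free, or incomplete debenzylation. The fallback sets out from 19 and separates the two tasks. H2 over Pd/C poisoned with Ph2S (EtOAc, rt) saturates only the alkene and gives (13S)-13-hydroxy-1-[2,4,6-tris(benzyloxy)phenyl]hexadecan-1-one F3. The three benzyl ethers of F3 are then cleaved without a reductant by BCl3 (6 equiv) and pentamethylbenzene as cation scavenger in CH2Cl2 at –78 °C, followed by a MeOH quench, which comes back to the route at target 20.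

## Further compounds

F1 | step 3 | methyl (11S)-11-hydroxytetradecanoate | COC(=O)CCCCCCCCC[C@@H](O)CCC
F2 | step 9 | trimethyl({1-[2,4,6-tris(benzyloxy)phenyl]ethenyl}oxy)silane | C=C(O[Si](C)(C)C)c1c(OCc2ccccc2)cc(OCc2ccccc2)cc1OCc1ccccc1
F3 | step 12 | (13S)-13-hydroxy-1-[2,4,6-tris(benzyloxy)phenyl]hexadecan-1-one | CCC[C@H](O)CCCCCCCCCCCC(=O)c1c(OCc2ccccc2)cc(OCc2ccccc2)cc1OCc1ccccc1
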